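**Retrosynthetic overview**

1. Target numbered as a benzo[b]oxepine: O1, C2 (CH–CH2Br), C3 (C–CH3)=C4, C5, C5a, C6 (CMe2), C7 (CHBr), C8, C9, C9a (C–CH3); ring A is the carbocycle, ring B the oxepene.
2. Last events: C2–H by hydride reduction of lactol 20 (oxocarbenium ion, attack anti to the axial C9a methyl); C2–CH2Br by addition of LiCH2Br to bromolactone 19.
3. Rings A then B close in one bromonium-triggered cation–olefin bicyclisation of the open-chain epoxy dienoate 15 (through bromohydrin 16): C7 comes from the enantiopure epoxide, C5a and C9a from anti addition across the 5E alkene, ring B from capture by the ester oxygen.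
4. Key disconnections C2–C3 and C5–C5a: they flank the C3(CH3)=C4–C5 unit of ring B, a (Z)-but-2-ene-2,4-diyl bridge with one allylic end (C5) and one vinylic, acyl-bearing end (C3). Before ring A exists C5a is a vinylic CH, so both bonds are made in one flask from the alkenyllithium of 6, the linchpin (Z)-1,3-dibromobut-2-ene 10 and Boc2O 11.
5. Building blocks: 6 from 5-bromo-2-methylpent-2-ene (acetylide alkylation, carboalumination–iodination, Shi epoxidation); 10 from but-2-yn-1-ol.

Key step: step 6

Remark (assumption on the chemistry): the D-fructose-derived ketone of the Shi epoxidation is taken to give the R epoxide of this prenyl-type alkene, as it does for related 2-methylalk-2-enes; R is needed because this carbon is inverted once on its way to the C7 bromide.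

**Route**

Step 1
Reactants: 1 5-bromo-2-methylpent-2-ene; 2 lithium acetylide–ethylenediamine complex (LiC≡CH·H2NCH2CH2NH2)
Product: 3 6-methylhept-5-en-1-yne
Conditions: DMSO, 10 → 25 °C
Reagents that add atoms: none
Why: SN2 alkylation of an acetylide by a primary homoallylic bromide, a standard terminal-alkyne synthesis; no stereocentre is formed.

Step 2
Reactants: 3 6-methylhept-5-en-1-yne
Product: 5 (E)-1-iodo-2,6-dimethylhepta-1,5-diene, via alkenylalane 4 (not isolated)
Conditions: Me3Al (2 equiv), Cp2ZrCl2 (0.2 equiv), CH2Cl2, 0 → 23 °C; then I2, THF, −30 → 0 °C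
Reagents that add atoms: trimethylaluminium, C[Al](C)C; iodine, II
Why: Negishi zirconium-catalysed carboalumination adds methyl and aluminium syn across the terminal alkyne (methyl at the internal carbon), and iodinolysis of the C–Al bond with retention should give only the E alkenyl iodide; the trisubstituted alkene does not react.

Step 3
Reactants: 5 (E)-1-iodo-2,6-dimethylhepta-1,5-diene
Product: 6 (R)-3-[(E)-4-iodo-3-methylbut-3-en-1-yl]-2,2-dimethyloxirane
Conditions: D-fructose-derived Shi ketone (0.3 equiv), Oxone (2KHSO5·KHSO4·K2SO4), K2CO3, Bu4NHSO4, MeCN–CH2(OMe)2 / aqueous Na2B4O7 buffer, 0 °C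
Reagents that add atoms: potassium peroxymonosulfate (active component of Oxone), [K+].[O-]S(=O)(=O)OO
Why: Shi epoxidation: the chiral dioxirane transfers oxygen through a spiro transition state to the electron-rich 2-methylalk-2-ene only (the iodoalkene is deactivated) and sets the epoxide CH carbon as R, the future C7.

Step 4
Reactants: 7 but-2-yn-1-ol
Product: 9 (Z)-3-bromobut-2-en-1-ol, via alkenylaluminate 8 (not isolated)
Conditions: NaAlH2(OCH2CH2OMe)2 (1.5 equiv), Et2O, 0 °C; EtOAc; then NBS, −78 °C
Reagents that add atoms: N-bromosuccinimide, O=C1CCC(=O)N1Br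
Why: alkoxide-directed anti-hydroalumination of the propargylic alcohol puts aluminium on C3 cis to the CH2O group in a five-membered aluminate, and brominolysis with retention should give the Z bromoalkene.

Step 5
Reactants: 9 (Z)-3-bromobut-2-en-1-ol
Product: 10 (Z)-1,3-dibromobut-2-ene
Conditions: PBr3 (0.4 equiv), Et2O, 0 °C
Reagents that add atoms: phosphorus tribromide, BrP(Br)Br
Why: PBr3 converts the primary allylic alcohol into the bromide by SN2 on its phosphite ester; the trisubstituted bromoalkene keeps its Z geometry.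

Step 6
Reactants: 6 (R)-3-[(E)-4-iodo-3-methylbut-3-en-1-yl]-2,2-dimethyloxirane; 10 (Z)-1,3-dibromobut-2-ene; 11 di-tert-butyl dicarbonate (Boc2O)
Product: 15 tert-butyl (2Z,5E)-8-[(2R)-3,3-dimethyloxiran-2-yl]-2,6-dimethylocta-2,5-dienoate, via alkenyllithium 12 (not isolated), via vinylic bromide 13 (not isolated), via vinyllithium 14 (not isolated)
Conditions: 6, t-BuLi (2.0 equiv), Et2O, −78 °C; CuBr·SMe2 (0.05 equiv), then 10, THF, −78 → −30 °C; t-BuLi (2.1 equiv), −78 °C; then 11, −78 → 0 °C; aqueous NH4Cl
Reagents that add atoms: none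
Why: One-flask three-component linchpin union: I/Li exchange of 6 gives the E alkenyllithium 12 with retention, which under copper catalysis displaces the allylic bromide of 10 in SN2 fashion (C5–C5a) to give 13; a second Br/Li exchange turns the remaining vinylic bromide into vinyllithium 14, which is acylated by Boc2O (C2–C3). The closest known reaction types are copper-catalysed allylic alkylation by organolithiums, halogen–lithium exchange of alkenyl halides with retention, and trapping of alkenyllithiums by Boc2O. No ring is closed and no stereocentre is created; the R epoxide is carried through unchanged. The step needs chemoselectivity (sp3 allylic C–Br before sp2 C–Br; exchange faster than epoxide opening), SN2 rather than SN2′ regioselectivity, and retention of both alkene geometries. These are secured by the inertness of the vinylic bromide to substitution and to exchange with an sp2 organolithium at −78 °C, by the fully substituted bromine-bearing γ-carbon of 10, by the hindered trisubstituted oxirane, and by the configurational stability of alkenyllithiums at this temperature. The 5E geometry (from the syn carbometallation) later dictates the trans ring fusion, and the 2Z geometry (from the anti hydroalumination) is what allows ring B to close.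

Step 7
Reactants: 15 tert-butyl (2Z,5E)-8-[(2R)-3,3-dimethyloxiran-2-yl]-2,6-dimethylocta-2,5-dienoate
Product: 16 tert-butyl (2Z,5E,9R)-10-bromo-9-hydroxy-2,6,10-trimethylundeca-2,5-dienoate
Conditions: LiBr (3 equiv), AcOH (3 equiv), THF, 0 → 23 °C
Reagents that add atoms: lithium bromide, [Li+].[Br-]
Why: acid-assisted anti opening of the trisubstituted epoxide by bromide at the tertiary carbon leaves the C–O bond of the stereocentre untouched (9R); the regioisomeric anti-bromohydrin, if formed, would lead to the same bromonium ion.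

Step 8
Reactants: 16 tert-butyl (2Z,5E,9R)-10-bromo-9-hydroxy-2,6,10-trimethylundeca-2,5-dienoate
Product: 19 (5aS,7S,9aS)-7-bromo-3,6,6,9a-tetramethyl-5a,6,7,8,9,9a-hexahydrobenzo[b]oxepin-2(5H)-one, via triflate 17 (not isolated), via bromonium ion 18 (not isolated)
Conditions: Tf2O (1.2 equiv), 2,6-di-tert-butyl-4-methylpyridine (2.5 equiv), CH2Cl2, −78 → −20 °C
Reagents that add atoms: none
Why: O-triflation is followed by displacement of triflate by the neighbouring tertiary bromine with inversion, giving one enantiomer of the bromonium ion; the 5E alkene attacks its tertiary carbon in a chair-like transition state (ring A, bromine equatorial) and the enoate carbonyl oxygen captures the tertiary cation anti with loss of isobutene (ring B), an enantiospecific bromonium-initiated cation–olefin bicyclisation with ester termination that sets C7 from the epoxide and C5a and C9a from the alkene geometry.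

Step 9
Reactants: 19 (5aS,7S,9aS)-7-bromo-3,6,6,9a-tetramethyl-5a,6,7,8,9,9a-hexahydrobenzo[b]oxepin-2(5H)-one
Product: 20 (5aS,7S,9aS)-7-bromo-2-(bromomethyl)-3,6,6,9a-tetramethyl-2,5,5a,6,7,8,9,9a-octahydrobenzo[b]oxepin-2-ol (both C2 epimers)
Conditions: BrCH2I (1.5 equiv), MeLi·LiBr (1.4 equiv), THF–Et2O, −78 °C; AcOH quench at −78 °C
Reagents that add atoms: bromoiodomethane, BrCI
Why: bromomethyllithium, generated by iodine–lithium exchange in the presence of the lactone, adds 1,2 to the carbonyl (carbenoid homologation of a carboxylic acid derivative), and the cold acidic quench keeps the lactol from closing to a spiro-epoxide; the C2 configuration is irrelevant because step 10 erases it.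

Step 10
Reactants: 20 (5aS,7S,9aS)-7-bromo-2-(bromomethyl)-3,6,6,9a-tetramethyl-2,5,5a,6,7,8,9,9a-octahydrobenzo[b]oxepin-2-ol
Product: 22 palisadin B [(2R,5aS,7S,9aS)-7-bromo-2-(bromomethyl)-3,6,6,9a-tetramethyl-2,5,5a,6,7,8,9,9a-octahydrobenzo[b]oxepine], via oxocarbenium ion 21 (not isolated)
Conditions: Et3SiH (5 equiv), TMSOTf (0.3 equiv), CH2Cl2, −78 → −40 °C
Reagents that add atoms: none
Why: ionic hydrogenation of the lactol: both epimers converge on the alkene-conjugated oxocarbenium ion, and hydride should add at C2 (next to oxygen, as in Ferrier-type additions) from the face opposite the axial C9a methyl, which leaves CH2Br syn to that methyl, i.e. 2R.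

**Compound list**

1 | 5-bromo-2-methylpent-2-ene | CC(C)=CCCBr | starting material
2 | lithium acetylide–ethylenediamine complex | [Li+].[C-]#C.NCCN | starting material
3 | 6-methylhept-5-en-1-yne | C#CCCC=C(C)C | intermediate
4 | (E)-(2,6-dimethylhepta-1,5-dien-1-yl)dimethylalane | C[Al](C)/C=C(\C)CCC=C(C)C | intermediate
5 | (E)-1-iodo-2,6-dimethylhepta-1,5-diene | I/C=C(\C)CCC=C(C)C | intermediate
6 | (R)-3-[(E)-4-iodo-3-methylbut-3-en-1-yl]-2,2-dimethyloxirane | CC1(C)O[C@@H]1CC/C(C)=C/I | intermediate
7 | but-2-yn-1-ol | CC#CCO | starting material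
8 | sodium 2,2-bis(2-methoxyethoxy)-3-methyl-2,5-dihydro-1,2-oxaluminol-2-uide (cyclic Z alkenylaluminate) | [Na+].CC1=CCO[Al-]1(OCCOC)OCCOC | intermediate
9 | (Z)-3-bromobut-2-en-1-ol | OC/C=C(\Br)C | intermediate
10 | (Z)-1,3-dibromobut-2-ene | BrC/C=C(\Br)C | intermediate
11 | di-tert-butyl dicarbonate | CC(C)(C)OC(=O)OC(=O)OC(C)(C)C | starting material
12 | {(1E)-4-[(2R)-3,3-dimethyloxiran-2-yl]-2-methylbut-1-en-1-yl}lithium | [Li]/C=C(\C)CC[C@H]1OC1(C)C | intermediate
13 | (3R)-3-[(3E,6Z)-7-bromo-3-methylocta-3,6-dien-1-yl]-2,2-dimethyloxirane | Br/C(C)=C\C/C=C(\C)CC[C@H]1OC1(C)C | intermediate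
14 | {(2E,5E)-8-[(2R)-3,3-dimethyloxiran-2-yl]-6-methylocta-2,5-dien-2-yl}lithium (lithium cis to C4, geometry of 13 retained) | [Li]/C(C)=C\C/C=C(\C)CC[C@H]1OC1(C)C | intermediate
15 | tert-butyl (2Z,5E)-8-[(2R)-3,3-dimethyloxiran-2-yl]-2,6-dimethylocta-2,5-dienoate | CC(C)(C)OC(=O)/C(C)=C\C/C=C(\C)CC[C@H]1OC1(C)C | intermediate
16 | tert-butyl (2Z,5E,9R)-10-bromo-9-hydroxy-2,6,10-trimethylundeca-2,5-dienoate | CC(C)(C)OC(=O)/C(C)=C\C/C=C(\C)CC[C@@H](O)C(C)(C)Br | intermediate
17 | tert-butyl (2Z,5E,9R)-10-bromo-2,6,10-trimethyl-9-(trifluoromethanesulfonyloxy)undeca-2,5-dienoate | CC(C)(C)OC(=O)/C(C)=C\C/C=C(\C)CC[C@@H](OS(=O)(=O)C(F)(F)F)C(C)(C)Br | intermediate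
18 | (S)-bromonium (2,2-dimethylbromiranium) triflate of the dienoate chain | CC(C)(C)OC(=O)/C(C)=C\C/C=C(\C)CC[C@@H]1[Br+]C1(C)C.[O-]S(=O)(=O)C(F)(F)F | intermediate
19 | (5aS,7S,9aS)-7-bromo-3,6,6,9a-tetramethyl-5a,6,7,8,9,9a-hexahydrobenzo[b]oxepin-2(5H)-one | CC1=CC[C@H]2C(C)(C)[C@@H](Br)CC[C@]2(C)OC1=O | intermediate
20 | (5aS,7S,9aS)-7-bromo-2-(bromomethyl)-3,6,6,9a-tetramethyl-2,5,5a,6,7,8,9,9a-octahydrobenzo[b]oxepin-2-ol (both C2 epimers) | CC1=CC[C@H]2C(C)(C)[C@@H](Br)CC[C@]2(C)OC1(O)CBr | intermediate
21 | (5aS,7S,9aS)-7-bromo-2-(bromomethyl)-3,6,6,9a-tetramethyl-5,5a,6,7,8,9-hexahydro-9aH-benzo[b]oxepin-1-ium triflate | CC1=CC[C@H]2C(C)(C)[C@@H](Br)CC[C@]2(C)[O+]=C1CBr.[O-]S(=O)(=O)C(F)(F)F | intermediate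
22 | palisadin B, (2R,5aS,7S,9aS)-7-bromo-2-(bromomethyl)-3,6,6,9a-tetramethyl-2,5,5a,6,7,8,9,9a-octahydrobenzo[b]oxepine | CC1=CC[C@H]2C(C)(C)[C@@H](Br)CC[C@]2(C)O[C@H]1CBr | target

**Step count and risks**

Total steps: 10. Longest linear sequence: 8 (steps 1, 2, 3, 6, 7, 8, 9, 10).

Step 8 is the most likely to fail. The hindered secondary hydroxyl next to the tertiary bromide may be sulfonylated slowly, so that the tertiary bromide eliminates or re-closes to the epoxide before the bromonium ion forms; the ring A cation may also lose a proton before the ester oxygen closes ring B. The fallback generates the same bromonium ion without activating oxygen. It sets out from 15: Ph3PBr2 (CH2Cl2, 0 °C) should open the epoxide with inversion at the secondary carbon to the vicinal dibromide tert-butyl (2Z,5E,9S)-9,10-dibromo-2,6,10-trimethylundeca-2,5-dienoate F1. AgOTf and 2,6-di-tert-butyl-4-methylpyridine (MeNO2–CH2Cl2, −25 °C) then abstract the tertiary bromide with participation of the secondary bromine, giving bromonium ion 18 and, by the same bicyclisation, 19, where it rejoins the route.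

Step 6 is second. Halogen–lithium scrambling between the alkenyllithium and the allylic bromide (homocoupling), attack of organolithium on the oxirane during the second exchange, or double addition of the vinyllithium to the new ester may erode the one-flask sequence. The fallback makes the two bonds in separate palladium-catalysed operations. It sets out from 6: alkenyllithium 12 (t-BuLi, −78 °C) is transmetallated with ZnBr2 to the alkenylzinc bromide bromo{(1E)-4-[(2R)-3,3-dimethyloxiran-2-yl]-2-methylbut-1-en-1-yl}zinc F2. Negishi coupling with 10 (Pd(PPh3)4, THF, 0 → 23 °C; the allylic C–Br adds oxidatively first) should give 13, which is now isolated. Hydroxycarbonylation of its vinylic bromide (Pd(OAc)2, dppf, CO 1 atm, H2O, Et3N, DMF, 60 °C) should give (2Z,5E)-8-[(2R)-3,3-dimethyloxiran-2-yl]-2,6-dimethylocta-2,5-dienoic acid F3, and esterification with Boc2O, DMAP and t-BuOH comes back to the route at 15.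

Step 9 is third. The thermally labile carbenoid may decompose before it adds, or the tetrahedral adduct may open to the bromomethyl ketone and take up a second carbenoid. The fallback brings in the extra carbon as a methylene group and the bromine as an electrophile. It sets out from 19: Petasis methylenation (Cp2TiMe2, toluene, 65 °C) should give the enol ether (5aS,7S,9aS)-7-bromo-3,6,6,9a-tetramethyl-2-methylidene-2,5,5a,6,7,8,9,9a-octahydrobenzo[b]oxepine F4. Bromomethoxylation at the exocyclic carbon (NBS, MeOH, 2,6-lutidine, −40 °C) should give the ketal (5aS,7S,9aS)-7-bromo-2-(bromomethyl)-2-methoxy-3,6,6,9a-tetramethyl-2,5,5a,6,7,8,9,9a-octahydrobenzo[b]oxepine F5. Under the conditions of step 10 (Et3SiH, TMSOTf) F5 ionises to oxocarbenium ion 21 and is reduced, so the fallback comes back to the route at 22.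

Further compounds
F1 | step 8 | tert-butyl (2Z,5E,9S)-9,10-dibromo-2,6,10-trimethylundeca-2,5-dienoate | CC(C)(C)OC(=O)/C(C)=C\C/C=C(\C)CC[C@H](Br)C(C)(C)Br
F2 | step 6 | bromo{(1E)-4-[(2R)-3,3-dimethyloxiran-2-yl]-2-methylbut-1-en-1-yl}zinc | Br[Zn]/C=C(\C)CC[C@H]1OC1(C)C
F3 | step 6 | (2Z,5E)-8-[(2R)-3,3-dimethyloxiran-2-yl]-2,6-dimethylocta-2,5-dienoic acid | OC(=O)/C(C)=C\C/C=C(\C)CC[C@H]1OC1(C)C
F4 | step 9 | (5aS,7S,9aS)-7-bromo-3,6,6,9a-tetramethyl-2-methylidene-2,5,5a,6,7,8,9,9a-octahydrobenzo[b]oxepine | CC1=CC[C@H]2C(C)(C)[C@@H](Br)CC[C@]2(C)OC1=C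
F5 | step 9 | (5aS,7S,9aS)-7-bromo-2-(bromomethyl)-2-methoxy-3,6,6,9a-tetramethyl-2,5,5a,6,7,8,9,9a-octahydrobenzo[b]oxepine | CC1=CC[C@H]2C(C)(C)[C@@H](Br)CC[C@]2(C)OC1(OC)CBr
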